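Plan
- The target is a (2S,3R,4R)-oxolane with the C2 aryl and C3 CH2OH trans and the C3 CH2OH and C4 benzyl cis. The retrosynthesis removes the phenol silyl group. It then cuts, in one retro-step, the exocyclic CH2–C(aryl) bond to the guaiacyl ring and the ring bond C3–C4. The last cuts are O1–C5 (allyl ether), the oxirane oxygen and the vinyl–carbinol C–C bond.
- Enabling feature: on the oxolane ring, C3 carries CH2OH, which is the trace of an oxirane opened at its inner carbon. Its neighbour C4 carries the exocyclic CH2, and O1 lies between C2 and C5. C3(radical)–C2–O1–C5–C4=CH2 is therefore a 3-oxa-5-hexenyl radical, and its 5-exo closure leaves a primary radical on exactly the carbon that must bond to the arene.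
- Forward order: veratraldehyde plus vinyl Grignard, kinetic-resolution epoxidation, O-allylation, Ni/Ti cascade with silylated 4-bromoguaiacol, desilylation. The cascade closes the only saturated ring and joins the second arene. Both coupling partners are electrophiles, united reductively through a radical.
- Stereochemistry: only C2 is set by catalysis (Sharpless, D-(−)-DIPT). C3 and C4 are relayed from C2 in one event, the chair-like radical closure. The oxirane stereocentre is sacrificial.

Key step: step 5

Assumption: the SMILES is read as a lariciresinol-type 7,9'-epoxylignan of (2S,3R,4R) configuration in which the phenol of the C2 aryl ring is methylated.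

Step 1
Reactants: 1 3,4-dimethoxybenzaldehyde; 2 vinylmagnesium bromide
Product: 3 rac-1-(3,4-dimethoxyphenyl)prop-2-en-1-ol
Conditions: THF, 0 °C; then sat. aq NH4Cl
Reagents that add atoms: none
Why: Grignard 1,2-addition to a non-enolisable aromatic aldehyde gives the aryl vinyl carbinol as the racemate, and the mild quench avoids acid-induced allylic transposition.

Step 2
Reactants: 3 rac-1-(3,4-dimethoxyphenyl)prop-2-en-1-ol
Product: 4 (R)-(3,4-dimethoxyphenyl)[(S)-oxiran-2-yl]methanol (erythro/anti epoxy alcohol)
Conditions: Ti(OiPr)4 (0.2 equiv), D-(−)-DIPT (0.24 equiv), TBHP (0.45 equiv), 4 Å MS, CH2Cl2, −20 °C, stopped below half conversion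
Reagents that add atoms: tert-butyl hydroperoxide CC(C)(C)OO
Why: In this Sharpless kinetic-resolution epoxidation with D-(−)-DIPT the (S)-carbinol is the fast-reacting enantiomer and is epoxidised to the erythro epoxy alcohol, so the benzylic C–O stereocentre (future C2) is selected by the catalyst while the (R)-carbinol stays behind.

Step 3
Reactants: 4 (R)-(3,4-dimethoxyphenyl)[(S)-oxiran-2-yl]methanol; 5 allyl bromide
Product: 6 (2S)-2-[(R)-(3,4-dimethoxyphenyl)(prop-2-en-1-yloxy)methyl]oxirane
Conditions: NaH, Bu4NI (cat.), THF, 0 °C
Reagents that add atoms: none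
Why: Williamson etherification of the sodium alkoxide with a reactive allylic bromide in an aprotic medium at low temperature should outrun Payne migration and touches neither stereocentre.

Step 4
Reactants: 7 4-bromo-2-methoxyphenol
Product: 8 (4-bromo-2-methoxyphenoxy)(tert-butyl)dimethylsilane
Conditions: TBSCl, imidazole, CH2Cl2, rt
Reagents that add atoms: tert-butyldimethylsilyl chloride CC(C)(C)[Si](C)(C)Cl
Why: Imidazole-promoted silylation of the phenol masks the acidic O–H for the reductive coupling and leaves the aryl C–Br bond untouched.

Step 5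
Reactants: 6 (2S)-2-[(R)-(3,4-dimethoxyphenyl)(prop-2-en-1-yloxy)methyl]oxirane; 8 (4-bromo-2-methoxyphenoxy)(tert-butyl)dimethylsilane
Product: 12 [(2S,3R,4R)-4-{[4-(tert-butyldimethylsilyloxy)-3-methoxyphenyl]methyl}-2-(3,4-dimethoxyphenyl)oxolan-3-yl]methanol, via open-chain titanoxy radical 9 (not isolated), via cyclised primary radical 10 (not isolated), via arylnickel bromide 11 (not isolated)
Conditions: NiCl2·glyme (10 mol %), 2,2'-bipyridine (10 mol %), Cp2TiCl2 (15 mol %), Mn (3 equiv), Et3N·HCl (1.3 equiv), 8 (1.5 equiv), DMPU, rt, slow addition of 6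
Reagents that add atoms: none
Why: Proposed new method: Cp2TiCl (from Cp2TiCl2 and Mn) opens the oxirane of 6 by single-electron transfer at the inner C–O bond to the secondary β-titanoxy radical 9, which adds to the O-allyl double bond to give the primary radical 10; 10 is captured by arylnickel(II) bromide 11 (oxidative addition of 8 to (bpy)Ni(0)), reductive elimination from Ni(III) forms the CH2–aryl bond, Et3N·HCl cleaves the O–Ti bond and Mn returns both metals to their reduced states. The closest known reaction types are the Ni/titanocene co-catalysed reductive arylation of epoxides with aryl bromides, the Ti(III)-mediated epoxide–olefin radical cyclisation (Nugent–RajanBabu type) of aryl-substituted epoxy allyl ethers, and the Ni-catalysed reductive cyclisation–arylation of olefinic alkyl halides, so that only the merger of these events is new. The one ring closed is the oxolane, by 5-exo-trig attack of C3 on C4 through a Beckwith–Houk chair with the C2 aryl group pseudo-equatorial. C3 and C4 are both controlled by the C2 stereocentre in that transition state: the CH2OTi arm on the planar radical carbon turns away from the aryl group (2,3-trans), and the preferences of 1-substituted (cis) and 2-substituted (trans) 5-hexenyl radicals reinforce each other to place the new CH2 cis to CH2OTi and trans to the aryl group, while the oxirane stereocentre is erased in 9. The step needs the right order of events, cyclisation before capture for 9 and nickel capture before reduction or H-abstraction for 10; the first is secured by the unimolecular, oxygen-accelerated closure competing only with bimolecular trapping by catalysts present in low concentration, the second by keeping Ti(III) catalytic, using a poor H-donor solvent, adding 6 slowly and using 8 in excess. The aryl bromide is preferred to the iodide so that no iodide accumulates to open the oxirane at its terminal carbon, and the phenol is silylated so that no acidic O–H quenches the aryl–nickel or titanium species.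

Step 6
Reactants: 12 [(2S,3R,4R)-4-{[4-(tert-butyldimethylsilyloxy)-3-methoxyphenyl]methyl}-2-(3,4-dimethoxyphenyl)oxolan-3-yl]methanol
Product: 13 4-{[(3R,4R,5S)-5-(3,4-dimethoxyphenyl)-4-(hydroxymethyl)oxolan-3-yl]methyl}-2-methoxyphenol (target)
Conditions: TBAF (1.1 equiv), AcOH (1.1 equiv), THF, 0 °C
Reagents that add atoms: none
Why: Fluoride-induced cleavage of the aryl silyl ether, buffered with AcOH, is orthogonal to the methyl ethers, the primary alcohol and the benzylic oxolane C–O bond and leaves all three stereocentres untouched.

Compound list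
1 | 3,4-dimethoxybenzaldehyde | COc1ccc(C=O)cc1OC | starting material
2 | vinylmagnesium bromide | C=C[Mg]Br | starting material
3 | rac-1-(3,4-dimethoxyphenyl)prop-2-en-1-ol | OC(c1ccc(OC)c(OC)c1)C=C | intermediate
4 | (R)-(3,4-dimethoxyphenyl)[(S)-oxiran-2-yl]methanol | O[C@H](c1ccc(OC)c(OC)c1)[C@@H]1CO1 | intermediate
5 | allyl bromide | C=CCBr | starting material
6 | (2S)-2-[(R)-(3,4-dimethoxyphenyl)(prop-2-en-1-yloxy)methyl]oxirane | C=CCO[C@H](c1ccc(OC)c(OC)c1)[C@@H]1CO1 | intermediate
7 | 4-bromo-2-methoxyphenol | COc1cc(Br)ccc1O | starting material
8 | (4-bromo-2-methoxyphenoxy)(tert-butyl)dimethylsilane | COc1cc(Br)ccc1O[Si](C)(C)C(C)(C)C | intermediate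
9 | open-chain secondary β-titanoxy radical, Cp2Ti(Cl)O–CH2–CH(radical)–CH(Ar)(O-allyl), Cp rings drawn σ-bonded | C=CCO[C@H](c1ccc(OC)c(OC)c1)[CH]CO[Ti](Cl)(C1C=CC=C1)C1C=CC=C1 | intermediate
10 | cyclised primary radical, 2,3-trans-3,4-cis oxolane with C4–CH2 radical and C3–CH2OTi(Cl)Cp2, Cp rings drawn σ-bonded | [CH2][C@H]1CO[C@H](c2ccc(OC)c(OC)c2)[C@H]1CO[Ti](Cl)(C3C=CC=C3)C3C=CC=C3 | intermediate
11 | [4-(tert-butyldimethylsilyloxy)-3-methoxyphenyl]nickel(II) bromide, 2,2'-bipyridine complex (ligand written separately) | COc1cc([Ni]Br)ccc1O[Si](C)(C)C(C)(C)C.c1ccc(-c2ccccn2)nc1 | intermediate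
12 | [(2S,3R,4R)-4-{[4-(tert-butyldimethylsilyloxy)-3-methoxyphenyl]methyl}-2-(3,4-dimethoxyphenyl)oxolan-3-yl]methanol | COc1cc(C[C@H]2CO[C@H](c3ccc(OC)c(OC)c3)[C@H]2CO)ccc1O[Si](C)(C)C(C)(C)C | intermediate
13 | 4-{[(3R,4R,5S)-5-(3,4-dimethoxyphenyl)-4-(hydroxymethyl)oxolan-3-yl]methyl}-2-methoxyphenol | COc1cc(C[C@H]2CO[C@H](c3ccc(OC)c(OC)c3)[C@H]2CO)ccc1O | target

Total steps: 6. Longest linear sequence: 5 (steps 1, 2, 3, 5, 6).

Steps most likely to fail

1. Step 5.
- Risk: the primary radical may be intercepted by Ti(III) or by an H-donor instead of by nickel. The open-chain radical may be arylated before it cyclises. The 3,4-cis control may be eroded with the unsubstituted allyl acceptor.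
- Fallback: the cascade is split into its two known halves. Setting out from 6, stoichiometric Cp2TiCl (Cp2TiCl2/Zn, THF, rt) performs the reductive epoxide–olefin cyclisation. The resulting primary alkyltitanium is quenched with I2 to give [(2S,3R,4R)-2-(3,4-dimethoxyphenyl)-4-(iodomethyl)oxolan-3-yl]methanol F1, at which stage diastereomers can be separated. A Ni-catalysed reductive cross-electrophile coupling of F1 with 8 (NiI2, 4,4'-di-tert-butyl-2,2'-bipyridine, Zn, DMPU, rt) then forms the same CH2–aryl bond and comes back to the route at 12.

2. Step 2.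
- Risk: the monosubstituted alkene may be epoxidised sluggishly. The electron-rich benzylic carbinol may ionise under Lewis acid. Discrimination between the enantiomers may be insufficient.
- Fallback: resolution and epoxidation are separated. Setting out from 3, lipase-catalysed acylation (CAL-B, vinyl acetate, MTBE, rt) should leave (S)-1-(3,4-dimethoxyphenyl)prop-2-en-1-ol F2 and convert its antipode into (R)-1-(3,4-dimethoxyphenyl)prop-2-en-1-yl acetate F3. Hydroxyl-directed epoxidation of F2 (VO(acac)2, TBHP, CH2Cl2, 0 °C) should favour the erythro isomer and comes back to the route at 4. The threo epimer (R)-(3,4-dimethoxyphenyl)[(R)-oxiran-2-yl]methanol F4 formed alongside needs no separation, because the oxirane stereocentre is erased in step 5.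

3. Step 3.
- Risk: Payne migration of the alkoxide to the internal epoxide, followed by allylation at the wrong oxygen.
- Fallback: no free alkoxide is generated. Setting out from 4, a Pd(0)-catalysed Tsuji–Trost O-allylation with allyl ethyl carbonate (Pd2(dba)3, dppb, THF, 60 °C) under neutral conditions comes back to the route at 6. It makes no new compound (entry F0).

Further compounds
F1 | step 5 | [(2S,3R,4R)-2-(3,4-dimethoxyphenyl)-4-(iodomethyl)oxolan-3-yl]methanol | IC[C@H]1CO[C@H](c2ccc(OC)c(OC)c2)[C@H]1CO
F2 | step 2 | (S)-1-(3,4-dimethoxyphenyl)prop-2-en-1-ol | O[C@H](c1ccc(OC)c(OC)c1)C=C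
F3 | step 2 | (R)-1-(3,4-dimethoxyphenyl)prop-2-en-1-yl acetate | CC(=O)O[C@@H](c1ccc(OC)c(OC)c1)C=C
F4 | step 2 | (R)-(3,4-dimethoxyphenyl)[(R)-oxiran-2-yl]methanol | O[C@H](c1ccc(OC)c(OC)c1)[C@H]1CO1
F0 | step 3 | none | none
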